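Everything rests on the azepine ring N4–C5H2–C6H2–C7H2–C8H=C9–C9a: its C6–C7 unit is an ethylene molecule held between an N-bound methylene (C5) and a vinylic carbon (C8) conjugated with the pyrrole. The last step exploits this: a photoredox radical relay adds the C5 radical, made by decarboxylating a pyrrol-1-ylacetic acid, to ethylene, and the new C7 radical closes 7-endo on the sulfonyl-bearing C8 of an exocyclic vinyl sulfone on ring C, whose loss of PhSO2 leaves the C8=C9 alkene. The precursor is the fully stereodefined bis-lactone tetrahydroindole bearing only N-CH2CO2H and C9=CH–SO2Ph.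

Key step: step 14

Remark on locants: Stemona-type numbering is used throughout (pyrrole N4, C9a, C1, C2, C3; azepine C5–C9; ring C = C9a, C9, C10 (ethyl), C11 (O), C12, C1; fused lactone C13 (methyl), C14 (C=O); side lactone C18 (OCH), C19, C20 (methyl), C21 (C=O)).
Assumption: (R)-methylsuccinic anhydride 2 is taken as commercial (it is the dehydration product of commercial (R)-methylsuccinic acid).

Step 1
Reactants: 1 1H-pyrrole; 2 (R)-methylsuccinic anhydride
Product: 5 methyl (2R)-2-methyl-4-oxo-4-(1H-pyrrol-2-yl)butanoate, via pyrrol-1-ylmagnesium bromide 3 (not isolated), via keto acid 4 (not isolated)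
Conditions: EtMgBr, THF/PhMe, 0 °C; 2, −40 °C to rt; aq. HCl work-up; MeOH, H2SO4 (cat.), 50 °C
Reagents that add atoms: methanol (CO)
Why: C-acylation of the pyrrole Grignard reagent at C2 by opening the anhydride at its less hindered, CH2-flanked carbonyl, then Fischer esterification; the (R)-methyl centre (later C20) comes unchanged from the chiral pool.

Step 2
Reactants: 5 methyl (2R)-2-methyl-4-oxo-4-(1H-pyrrol-2-yl)butanoate
Product: 6 methyl (2R)-4-(4-formyl-1H-pyrrol-2-yl)-2-methyl-4-oxobutanoate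
Conditions: Cl2CHOMe, AlCl3, CH2Cl2/MeNO2, −20 to 0 °C; H2O
Reagents that add atoms: dichloromethyl methyl ether (COC(Cl)Cl); water (O)
Why: Rieche formylation, in which the 2-acyl group deactivates the two conjugated ring positions and sends the electrophile to pyrrole C4 (the future C1); no stereocentre is touched.

Step 3
Reactants: 6 methyl (2R)-4-(4-formyl-1H-pyrrol-2-yl)-2-methyl-4-oxobutanoate; 7 nitromethane
Product: 8 methyl (2R)-2-methyl-4-{4-[(E)-2-nitroethenyl]-1H-pyrrol-2-yl}-4-oxobutanoate
Conditions: NH4OAc (0.3 equiv), MeNO2 (solvent), 90 °C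
Reagents that add atoms: none
Why: Henry (nitroaldol) condensation with dehydration should give the conjugated nitroalkene in its thermodynamically preferred E geometry.

Step 4
Reactants: 8 (E)-nitroalkene; 9 propanal
Product: 10 syn-(2R,3S)-γ-nitroaldehyde (methyl (2R)-2-methyl-4-{4-[(2S,3R)-3-methyl-1-nitro-4-oxobutan-2-yl]-1H-pyrrol-2-yl}-4-oxobutanoate)
Conditions: (S)-α,α-diphenylprolinol trimethylsilyl ether (10 mol %), 4-nitrophenol (10 mol %), PhMe/CH2Cl2, 0 °C to rt
Reagents that add atoms: none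
Why: Enamine-catalysed asymmetric Michael addition, in which the shielded anti-(E)-enamine of propanal attacks the nitroalkene through an acyclic synclinal transition state, so that the (S)-catalyst should set C13 (R, methyl) and C12 (S, pyrrolyl) as the syn adduct.

Step 5
Reactants: 10 syn-γ-nitroaldehyde
Product: 12 methyl (2R,3S)-3-{5-[(3R)-4-methoxy-3-methyl-4-oxobutanoyl]-1H-pyrrol-3-yl}-2-methyl-4-nitrobutanoate, via nitro acid 11 (not isolated)
Conditions: NaClO2, NaH2PO4, 2-methyl-2-butene, t-BuOH/H2O, 0 °C; then TMSCHN2, PhMe/MeOH, 0 °C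
Reagents that add atoms: sodium chlorite ([Na+].[O-]Cl=O); trimethylsilyldiazomethane (C[Si](C)(C)C=[N+]=[N-])
Why: Pinnick oxidation followed by diazoalkane methylation, neither basic enough to epimerise C13, with the HOCl scavenger protecting the acyl-deactivated pyrrole.

Step 6
Reactants: 12 nitro diester
Product: 14 methyl (2R,3S)-3-{5-[(3R)-4-methoxy-3-methyl-4-oxobutanoyl]-1H-pyrrol-3-yl}-2-methyl-4-oxobutanoate, via sodium nitronate 13 (not isolated)
Conditions: NaOMe (1.05 equiv), MeOH, 0 °C; then TiCl3, NH4OAc, THF/H2O (pH 5–6), 0 °C to rt; used crude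
Reagents that add atoms: water (O)
Why: Nef reaction in its reductive variant, in which trivalent titanium reduces the nitronate to the imine that hydrolyses to the C11 aldehyde near neutral pH, so that the enolisable C12 centre should survive.

Step 7
Reactants: 15 (Z)-pent-2-ene; 16 2-isopropoxy-4,4,5,5-tetramethyl-1,3,2-dioxaborolane
Product: 18 2-[(2Z)-pent-2-en-1-yl]-4,4,5,5-tetramethyl-1,3,2-dioxaborolane, via (Z)-pent-2-enylpotassium 17 (not isolated)
Conditions: n-BuLi, KOt-Bu, THF, −50 °C; 16, −78 °C; HCl/Et2O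
Reagents that add atoms: none
Why: Superbase allylic metalation at the methyl group gives the configurationally stable endo (Z) allylpotassium, which is borylated at its primary terminus with retention of the Z geometry.

Step 8
Reactants: 14 aldehyde; 18 (Z)-pent-2-enyl pinacol boronate
Product: 20 methyl (2R)-2-methyl-4-{4-[(2R,3S,4R)-4-methyl-5-oxo-2-[(3S)-pent-1-en-3-yl]oxolan-3-yl]-1H-pyrrol-2-yl}-4-oxobutanoate, via hydroxy ester 19 (not isolated)
Conditions: (R)-TRIP phosphoric acid (5 mol %), 4 Å MS, PhMe, −30 °C; then PPTS (cat.), PhMe, 60 °C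
Reagents that add atoms: none
Why: Allylboration through a closed chair (Zimmerman–Traxler) transition state, in which the Z γ-ethyl group makes C10-ethyl and C11-OH syn while the chiral acid directs attack to the Re face and reinforces the anti-Felkin preference of Z allylboronates (pyrrolyl anti to the incoming carbon) to give 10S,11R; acid-catalysed lactonisation then closes the γ-lactone with the C10 chain and the pyrrole cis.

Step 9
Reactants: 20 vinyl lactone; 21 phenyl vinyl sulfone
Product: 22 methyl (2R)-2-methyl-4-{4-[(2R,3S,4R)-4-methyl-5-oxo-2-[(1E,3S)-1-(phenylsulfonyl)pent-1-en-3-yl]oxolan-3-yl]-1H-pyrrol-2-yl}-4-oxobutanoate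
Conditions: second-generation Hoveyda–Grubbs catalyst (5 mol %), 21 (3 equiv), CH2Cl2, 40 °C
Reagents that add atoms: none
Why: Olefin cross-metathesis of a terminal alkene with an electron-poor vinyl sulfone that does not homodimerise should give the E vinyl sulfone without touching the stereocentres.

Step 10
Reactants: 22 (E)-vinyl sulfone; 23 tert-butyl bromoacetate
Product: 24 N-(tert-butoxycarbonylmethyl)pyrrole (tert-butyl ester of the N4-acetic acid of 22)
Conditions: K2CO3, DMF, 0 °C to rt
Reagents that add atoms: none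
Why: SN2 N-alkylation of the acidic 2-acylpyrrole N–H under a carbonate base too weak to enolise the lactone or isomerise the vinyl sulfone.

Step 11
Reactants: 24 N-alkylated vinyl sulfone
Product: 25 tricyclic exocyclic (E)-vinyl sulfone (ring C closed between C9a and C9)
Conditions: Pd(O2CCF3)2 (10 mol %), t-BuOOBz, AcOH/1,4-dioxane/DMSO, 0.01 M, 70 °C
Reagents that add atoms: none
Why: Intramolecular oxidative Heck (Fujiwara–Moritani) reaction, in which divalent palladium metalates the free pyrrole α-carbon C9a, 6-exo-trig insertion occurs at the sulfone β-carbon C9 and β-hydride elimination of the C9 hydrogen gives the exocyclic vinyl sulfone; C10–C13 are untouched and the alkene geometry is irrelevant for step 14.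

Step 12
Reactants: 25 tricyclic vinyl sulfone keto ester
Product: 27 tert-butyl ester bis-lactone, via hydroxy ester 26 (not isolated)
Conditions: RuCl(p-cymene)[(R,R)-TsDPEN] (2 mol %), HCO2H/Et3N (5:2), CH2Cl2, 30 °C; then 40 °C
Reagents that add atoms: none
Why: Asymmetric transfer hydrogenation (Noyori–Ikariya type) of the pyrrolyl ketone, in which the (R,R)-catalyst should deliver hydride to give the (18R)-carbinol under catalyst control; the γ-hydroxy ester then lactonises to the cis-α-methyl lactone because C20 is already R.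

Step 13
Reactants: 27 tert-butyl ester bis-lactone
Product: 28 N4-acetic acid bis-lactone
Conditions: CF3CO2H/CH2Cl2 (1:4), 0 °C
Reagents that add atoms: none
Why: Acidolysis of the tert-butyl ester with E1 loss of isobutene; the conjugated vinyl sulfone deactivates the pyrrole and should protect the C18–O bond from ionisation.

Step 14
Reactants: 28 N4-acetic acid bis-lactone; 29 ethene
Product: 30 CNP0324368.1
Conditions: [Ir(dF(CF3)ppy)2(dtbbpy)]PF6 (2 mol %), K2HPO4 (1 equiv), ethene (25 bar), MeCN (2 mM), 450 nm LEDs, 25 °C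
Reagents that add atoms: none
Why: Proposed new method: the excited iridium photocatalyst oxidises the carboxylate of 28, loss of CO2 gives the N-CH2 radical (C5), which adds to ethene, and the primary C7 radical attacks the sulfonyl-bearing C8, after which the C9 radical expels PhSO2•, whose reduction to sulfinate by the reduced photocatalyst closes a redox-neutral cycle. The closest known reaction types are the photoredox decarboxylative vinylation of α-amino acids with vinyl sulfones and Giese-type radical additions to ethene under pressure; their merger into a three-component annulation is new. The azepine closes by 7-endo-trig radical addition at the CH terminus, favoured over 6-exo attack because C9 is fully substituted and endo attack gives a tertiary, pyrrole-stabilised radical. No stereocentre is formed and the six existing ones are not at radical or acidic positions; the position of the ring alkene (C8=C9) is fixed by β-scission of the C8–S bond, not by proton loss. The step needs ethene capture before the C5 radical is lost: direct 5-endo closure on C8 would give a strained peri-fused 5-5-6 system, and intermolecular addition is suppressed by high dilution and ethene pressure.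

Compound list
1 | 1H-pyrrole | c1cc[nH]c1 | starting material
2 | (R)-methylsuccinic anhydride, (3R)-3-methyloxolane-2,5-dione | C[C@@H]1CC(=O)OC1=O | starting material
3 | pyrrol-1-ylmagnesium bromide | Br[Mg]n1cccc1 | intermediate
4 | (2R)-2-methyl-4-oxo-4-(1H-pyrrol-2-yl)butanoic acid | OC(=O)[C@H](C)CC(=O)c1ccc[nH]1 | intermediate
5 | methyl (2R)-2-methyl-4-oxo-4-(1H-pyrrol-2-yl)butanoate | COC(=O)[C@H](C)CC(=O)c1ccc[nH]1 | intermediate
6 | methyl (2R)-4-(4-formyl-1H-pyrrol-2-yl)-2-methyl-4-oxobutanoate | COC(=O)[C@H](C)CC(=O)c1cc(C=O)c[nH]1 | intermediate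
7 | nitromethane | C[N+](=O)[O-] | starting material
8 | methyl (2R)-2-methyl-4-{4-[(E)-2-nitroethenyl]-1H-pyrrol-2-yl}-4-oxobutanoate | COC(=O)[C@H](C)CC(=O)c1cc(/C=C/[N+](=O)[O-])c[nH]1 | intermediate
9 | propanal | CCC=O | starting material
10 | methyl (2R)-2-methyl-4-{4-[(2S,3R)-3-methyl-1-nitro-4-oxobutan-2-yl]-1H-pyrrol-2-yl}-4-oxobutanoate (syn Michael adduct) | O=C[C@H](C)[C@H](C[N+](=O)[O-])c2c[nH]c(C(=O)C[C@@H](C)C(=O)OC)c2 | intermediate
11 | (2R,3S)-3-{5-[(3R)-4-methoxy-3-methyl-4-oxobutanoyl]-1H-pyrrol-3-yl}-2-methyl-4-nitrobutanoic acid | OC(=O)[C@H](C)[C@H](C[N+](=O)[O-])c2c[nH]c(C(=O)C[C@@H](C)C(=O)OC)c2 | intermediate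
12 | methyl (2R,3S)-3-{5-[(3R)-4-methoxy-3-methyl-4-oxobutanoyl]-1H-pyrrol-3-yl}-2-methyl-4-nitrobutanoate | COC(=O)[C@H](C)[C@H](C[N+](=O)[O-])c2c[nH]c(C(=O)C[C@@H](C)C(=O)OC)c2 | intermediate
13 | sodium nitronate of 12 (aci-nitro salt at the former CH2NO2 carbon) | COC(=O)[C@H](C)[C@H](C=[N+]([O-])[O-])c2c[nH]c(C(=O)C[C@@H](C)C(=O)OC)c2.[Na+] | intermediate
14 | methyl (2R,3S)-3-{5-[(3R)-4-methoxy-3-methyl-4-oxobutanoyl]-1H-pyrrol-3-yl}-2-methyl-4-oxobutanoate | COC(=O)[C@H](C)[C@H](C=O)c2c[nH]c(C(=O)C[C@@H](C)C(=O)OC)c2 | intermediate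
15 | (Z)-pent-2-ene | C/C=C\CC | starting material
16 | 2-isopropoxy-4,4,5,5-tetramethyl-1,3,2-dioxaborolane | CC(C)OB1OC(C)(C)C(C)(C)O1 | starting material
17 | (Z)-pent-2-enylpotassium | CC/C=C\C[K] | intermediate
18 | 2-[(2Z)-pent-2-en-1-yl]-4,4,5,5-tetramethyl-1,3,2-dioxaborolane | CC/C=C\CB1OC(C)(C)C(C)(C)O1 | intermediate
19 | methyl (2R,3S,4R,5S)-5-ethyl-4-hydroxy-3-{5-[(3R)-4-methoxy-3-methyl-4-oxobutanoyl]-1H-pyrrol-3-yl}-2-methylhept-6-enoate | COC(=O)[C@H](C)[C@@H](c2c[nH]c(C(=O)C[C@@H](C)C(=O)OC)c2)[C@H](O)[C@@H](CC)C=C | intermediate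
20 | methyl (2R)-2-methyl-4-{4-[(2R,3S,4R)-4-methyl-5-oxo-2-[(3S)-pent-1-en-3-yl]oxolan-3-yl]-1H-pyrrol-2-yl}-4-oxobutanoate | C=C[C@H](CC)[C@H]1OC(=O)[C@H](C)[C@H]1c2c[nH]c(C(=O)C[C@@H](C)C(=O)OC)c2 | intermediate
21 | phenyl vinyl sulfone | C=CS(=O)(=O)c1ccccc1 | starting material
22 | methyl (2R)-2-methyl-4-{4-[(2R,3S,4R)-4-methyl-5-oxo-2-[(1E,3S)-1-(phenylsulfonyl)pent-1-en-3-yl]oxolan-3-yl]-1H-pyrrol-2-yl}-4-oxobutanoate | O=S(=O)(/C=C/[C@H](CC)[C@H]1OC(=O)[C@H](C)[C@H]1c2c[nH]c(C(=O)C[C@@H](C)C(=O)OC)c2)c3ccccc3 | intermediate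
23 | tert-butyl bromoacetate | BrCC(=O)OC(C)(C)C | starting material
24 | tert-butyl 2-{2-[(3R)-4-methoxy-3-methyl-4-oxobutanoyl]-4-[(2R,3S,4R)-4-methyl-5-oxo-2-[(1E,3S)-1-(phenylsulfonyl)pent-1-en-3-yl]oxolan-3-yl]-1H-pyrrol-1-yl}acetate | O=S(=O)(/C=C/[C@H](CC)[C@H]1OC(=O)[C@H](C)[C@H]1c2cn(CC(=O)OC(C)(C)C)c(C(=O)C[C@@H](C)C(=O)OC)c2)c3ccccc3 | intermediate
25 | tricyclic Heck product: C9a bonded to C9, which carries the exocyclic (E)-CH–SO2Ph; ring C with (10S)-ethyl and the cis-fused (11R,12S,13R)-13-methyl γ-lactone (O on C11); N4–CH2CO2t-Bu; C3–C(=O)CH2-(R)-CH(CH3)CO2CH3 | CC[C@H]1/C(=C\S(=O)(=O)c2ccccc2)c3c(cc(C(=O)C[C@@H](C)C(=O)OC)n3CC(=O)OC(C)(C)C)[C@H]4[C@@H]1OC(=O)[C@@H]4C | intermediate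
26 | as 25 with the C3 ketone reduced to the (18R)-alcohol | CC[C@H]1/C(=C\S(=O)(=O)c2ccccc2)c3c(cc([C@H](O)C[C@@H](C)C(=O)OC)n3CC(=O)OC(C)(C)C)[C@H]4[C@@H]1OC(=O)[C@@H]4C | intermediate
27 | as 25 with the C3 side chain closed to the (18R,20R)-cis-α-methyl-γ-lactone (tert-butyl ester) | CC[C@H]1/C(=C\S(=O)(=O)c2ccccc2)c3c(cc([C@H]5C[C@@H](C)C(=O)O5)n3CC(=O)OC(C)(C)C)[C@H]4[C@@H]1OC(=O)[C@@H]4C | intermediate
28 | free N4-acetic acid of 27 | CC[C@H]1/C(=C\S(=O)(=O)c2ccccc2)c3c(cc([C@H]5C[C@@H](C)C(=O)O5)n3CC(=O)O)[C@H]4[C@@H]1OC(=O)[C@@H]4C | intermediate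
29 | ethene | C=C | starting material
30 | CNP0324368.1, (10S,11R,12S,13R,18R,20R) | CC[C@H]1C2=CCCCn3c([C@H]4C[C@@H](C)C(=O)O4)cc(c32)[C@H]2[C@@H]1OC(=O)[C@@H]2C | target

Total steps: 14. Longest linear sequence: 13 (steps 1–6 and 8–14; step 7 makes the allylboronate).

Steps most likely to fail

Step 14 (Proposed new method). The C5 radical may be consumed before it meets ethene, by hydrogen abstraction or by addition to the vinyl sulfone of a second molecule, and the electron-rich vinylpyrrole product may be oxidised by the excited photocatalyst. The fallback uses known chemistry and puts the three-carbon chain on nitrogen first, so that ring closure forms only C7–C8. It sets out from 22 and returns at 30. N-Alkylation of 22 with excess 1,3-dibromopropane (K2CO3, DMF) should give the N-(3-bromopropyl)pyrrole F1. The oxidative Heck conditions of step 11 should give the tricyclic bromide F2. Transfer hydrogenation as in step 12 should give the hydroxy ester F3 (not isolated) and then the bromo bis-lactone F4. Slow addition of Bu3SnH with AIBN (PhH, 80 °C, 3 mM) should close the azepine by 7-endo radical addition to C8 and β-elimination of PhSO2•, a tin-mediated cyclisation–fragmentation of known type, to give 30.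

Step 11. Palladation may occur at C2 (directed by the ketone) instead of C9a, and the palladium hydride formed may move the new alkene into ring C, which would erase C10. The fallback fixes the site by pre-functionalisation. It sets out from 24 and returns at 25. Iodination with NIS (DMF, 0 °C) at the only free α-carbon should give the C9a iodide F5. A Mizoroki–Heck cyclisation through zerovalent palladium (Pd(OAc)2, PPh3, Ag2CO3, MeCN, 70 °C) should then give 25, the silver salt removing iodide and limiting hydride re-addition.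

Step 8. Aldehyde 14 may enolise and lose its C12 configuration before C–C bond formation, facial control may be incomplete, and the later cross-metathesis of the branched alkene may be slow. The fallback replaces allylboration and metathesis by an auxiliary-controlled aldol. It sets out from 14 and returns at 22. An Evans syn-aldol with (R)-4-benzyl-3-butanoyl-1,3-oxazolidin-2-one (Bu2BOTf, i-Pr2NEt, CH2Cl2, −78 °C) should give the syn-aldol adduct F6, which lactonises (PPTS) to the lactone imide F7. LiSEt (THF, 0 °C) should give the thioester F8, and Fukuyama reduction (Et3SiH, Pd/C, acetone) the aldehyde F9. Horner–Wadsworth–Emmons olefination with diethyl [(phenylsulfonyl)methyl]phosphonate (LiCl, DBU, MeCN) should then give 22.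

Further compounds
F1 | step 14 | N-(3-bromopropyl) analogue of 24 (3-bromopropyl on N4 in place of CH2CO2t-Bu) | O=S(=O)(/C=C/[C@H](CC)[C@H]1OC(=O)[C@H](C)[C@H]1c2cn(CCCBr)c(C(=O)C[C@@H](C)C(=O)OC)c2)c3ccccc3
F2 | step 14 | N-(3-bromopropyl) analogue of 25 | CC[C@H]1/C(=C\S(=O)(=O)c2ccccc2)c3c(cc(C(=O)C[C@@H](C)C(=O)OC)n3CCCBr)[C@H]4[C@@H]1OC(=O)[C@@H]4C
F3 | step 14 | N-(3-bromopropyl) analogue of 26, (18R)-hydroxy ester | CC[C@H]1/C(=C\S(=O)(=O)c2ccccc2)c3c(cc([C@H](O)C[C@@H](C)C(=O)OC)n3CCCBr)[C@H]4[C@@H]1OC(=O)[C@@H]4C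
F4 | step 14 | N-(3-bromopropyl) analogue of 27, bromo bis-lactone | CC[C@H]1/C(=C\S(=O)(=O)c2ccccc2)c3c(cc([C@H]5C[C@@H](C)C(=O)O5)n3CCCBr)[C@H]4[C@@H]1OC(=O)[C@@H]4C
F5 | step 11 | C9a-iodo derivative of 24 (iodine on the pyrrole α-carbon between N4 and C1) | O=S(=O)(/C=C/[C@H](CC)[C@H]1OC(=O)[C@H](C)[C@H]1c2c(I)n(CC(=O)OC(C)(C)C)c(C(=O)C[C@@H](C)C(=O)OC)c2)c3ccccc3
F6 | step 8 | syn-aldol adduct of 14 (C11 hydroxy ester; C9 as N-acyl (R)-4-benzyloxazolidinone) | COC(=O)[C@H](C)[C@@H](c1c[nH]c(C(=O)C[C@@H](C)C(=O)OC)c1)[C@H](O)[C@@H](CC)C(=O)N2[C@H](Cc3ccccc3)COC2=O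
F7 | step 8 | lactone imide (γ-lactone of F6; C9 as N-acyl oxazolidinone) | CC[C@@H](C(=O)N1[C@H](Cc2ccccc2)COC1=O)[C@H]3OC(=O)[C@H](C)[C@H]3c4c[nH]c(C(=O)C[C@@H](C)C(=O)OC)c4
F8 | step 8 | S-ethyl thioester at C9 | CC[C@@H](C(=O)SCC)[C@H]3OC(=O)[C@H](C)[C@H]3c4c[nH]c(C(=O)C[C@@H](C)C(=O)OC)c4
F9 | step 8 | C9 aldehyde | CC[C@@H](C=O)[C@H]3OC(=O)[C@H](C)[C@H]3c4c[nH]c(C(=O)C[C@@H](C)C(=O)OC)c4
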